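**Plan**

- Retrosynthesis: the enyne C(sp)–C(sp2) bond is cut first (Sonogashira: oxolane alkyne 17 + iodo-bromotriene 28). Next come the oxolane C5–C≡ bond and one CH2 of the ester chain, and last the two ring bonds that join C2 and C5 to the C3–C4 unit.
- Enabling feature: in the oxolane ring, O1 with its two CH neighbours C2 and C5 is a carbonyl ylide and the unsubstituted C3–C4 pair is an ethylene. Tying C2 to C5 through three carbons at ketone level (they become three of the four butanoate carbons) turns this ylide into the aromatic pyrylium-3-olate, which is made from furfuryl alcohol.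
- Forward: the ylide adds to phenyl vinyl sulfide (ethylene equivalent, sulfur removed with Raney Ni), closing the oxolane inside an 8-oxabicyclo[3.2.1]octan-2-one. The temporary seven-membered ring is then cut by Baeyer–Villiger oxidation and alkynylative opening of the acyl acetal, and the chain is lengthened by one carbon (Arndt–Eistert).
- The side chain is built from hept-6-yn-1-ol and propargyl alcohol (hydrozirconation–iodination, Wittig, bromodestannylation) and joined last.
- Stereochemistry: C2 (R) comes from a ketoreductase kinetic resolution of the racemic bicyclic ketone. C5 (S) comes from alkynyl attack trans to the tethered carboxylate. 3E comes from syn-hydrozirconation, 9Z from a salt-free Wittig reaction, and 11E from hydrostannation and bromodestannylation with retention.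

Key step: step 3

Assumption: the ketoreductase that reduces the (1S,5R)-ketone is taken from a screening panel and the by-product alcohol is drawn with an equatorial hydroxyl for definiteness; adduct 6 is drawn as the 6-regioisomer, and any 7-isomer or exo/endo isomer converges on 7 in step 4.

**Route**

Step 1
Reactants: 1 furan-2-ylmethanol (furfuryl alcohol)
Product: 2 6-hydroxy-2H-pyran-3(6H)-one (racemic hemiacetal)
Conditions: mCPBA, CH2Cl2, 0 → 20 °C
Reagents that add atoms: 3-chloroperoxybenzoic acid (mCPBA), OOC(=O)c1cccc(Cl)c1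
Why: Achmatowicz rearrangement: oxidation of the furan at C2/C5 and reclosure of the ene-dione onto the hydroxymethyl oxygen should give the pyranone; the anomeric centre is of no consequence.

Step 2
Reactants: 2 6-hydroxy-2H-pyran-3(6H)-one
Product: 3 5-oxo-5,6-dihydro-2H-pyran-2-yl acetate (6-acetoxy-2H-pyran-3(6H)-one, racemic)
Conditions: Ac2O, pyridine, DMAP (cat.), CH2Cl2, 0 °C
Reagents that add atoms: acetic anhydride, CC(=O)OC(C)=O
Why: DMAP-catalysed O-acylation of the hemiacetal installs the leaving group needed to generate the ylide.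

Step 3
Reactants: 3 5-oxo-5,6-dihydro-2H-pyran-2-yl acetate; 4 phenyl vinyl sulfide
Product: 6 rac-6-(phenylsulfanyl)-8-oxabicyclo[3.2.1]oct-3-en-2-one (bridgeheads cis, exo/endo mixture at C6), via pyrylium-3-olate 5 (not isolated)
Conditions: 4 (5 equiv), Et3N (1.2 equiv, added slowly), CH2Cl2, 20 °C
Reagents that add atoms: none
Why: Et3N removes a C2 proton of 3 and the enolate expels acetate from C6 to give the aromatic 6π pyrylium-3-olate 5, in which O1 with C2 and C6 is a carbonyl ylide; this adds across C2/C6 to the C=C bond of 4 in a concerted suprafacial [5+2] (1,3-dipolar) cycloaddition, the closest known type being the base-induced oxidopyrylium–alkene cycloaddition of 6-acetoxypyranones with vinyl ethers and acrylic partners. Both new C–C bonds form in this one event, which closes the oxolane ring (O8, C1, C7, C6, C5) and the seven-membered enone ring together as a bridged bicycle by cycloaddition, not by a separate cyclisation. The bridgehead centres C1 and C5 are necessarily cis because both bonds form on one face of the planar ylide; ylide and alkene are achiral, so 6 is racemic and the absolute configuration is settled in step 5. The position and configuration of the sulfur-bearing carbon need no control because step 4 replaces sulfur by hydrogen. The selectivity that matters is cycloaddition over dimerisation of the ylide, which should be secured by the excess of the high-HOMO vinyl sulfide and the slow addition of base.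

Step 4
Reactants: 6 rac-6-(phenylsulfanyl)-8-oxabicyclo[3.2.1]oct-3-en-2-one
Product: 7 rac-8-oxabicyclo[3.2.1]octan-2-one
Conditions: Raney Ni (W-2, deactivated with acetone), H2 (1 atm), EtOH, 20 °C
Reagents that add atoms: none
Why: reductive desulfurisation cleaves both C–S bonds and the conjugated C3=C4 bond is hydrogenated in the same operation, so the activating group is erased and all isomers of 6 converge on one ketone.

Step 5
Reactants: 7 rac-8-oxabicyclo[3.2.1]octan-2-one
Product: 8 (1R,5S)-8-oxabicyclo[3.2.1]octan-2-one (the unreduced enantiomer)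
Conditions: ketoreductase (NADPH-dependent, selective for the (1S,5R)-ketone), NADP+ (cat.), propan-2-ol, phosphate buffer pH 7, 30 °C, stopped near half conversion
Reagents that add atoms: none
Why: enzymatic kinetic resolution by enantiomer-selective carbonyl reduction: the chiral active site should reduce only the (1S,5R)-ketone, so the recovered (1R,5S)-ketone carries the configuration of the carbon that becomes C2 of the target.

Step 6
Reactants: 8 (1R,5S)-8-oxabicyclo[3.2.1]octan-2-one
Product: 9 (1S,6S)-2,9-dioxabicyclo[4.2.1]nonan-3-one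
Conditions: mCPBA, CH2Cl2, 0 → 20 °C
Reagents that add atoms: 3-chloroperoxybenzoic acid (mCPBA), OOC(=O)c1cccc(Cl)c1
Why: Baeyer–Villiger oxidation with migration of the electron-rich α-alkoxy bridgehead carbon (retention) inserts oxygen between C1 and C2 and turns the temporary carbocycle into an acyl acetal.

Step 7
Reactants: 9 (1S,6S)-2,9-dioxabicyclo[4.2.1]nonan-3-one; 10 tributyl[(trimethylsilyl)ethynyl]stannane
Product: 12 3-[(2S,5S)-5-[(trimethylsilyl)ethynyl]oxolan-2-yl]propanoic acid, via tributylstannyl ester 11 (not isolated)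
Conditions: 10 (1.5 equiv), TMSOTf (20 mol %), CH2Cl2, −78 → −20 °C; then aq. KF, 1 M HCl
Reagents that add atoms: none
Why: Lewis-acid ionisation of the acyl acetal gives an oxolan-2-ylium ion whose carboxylate leaving group stays tethered on the face cis to the side chain, so the alkynylstannane (ipso substitution at tin, C-glycosylation type) should attack the opposite face with inversion and set the trans (5S) centre.

Step 8
Reactants: 12 3-[(2S,5S)-5-[(trimethylsilyl)ethynyl]oxolan-2-yl]propanoic acid
Product: 14 1-diazo-4-[(2S,5S)-5-[(trimethylsilyl)ethynyl]oxolan-2-yl]butan-2-one, via acid chloride 13 (not isolated)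
Conditions: (COCl)2, DMF (cat.), CH2Cl2, 0 → 20 °C, evaporate; then CH2N2 (2.5 equiv), Et2O, 0 °C
Reagents that add atoms: diazomethane, C=[N+]=[N-]
Why: first stage of the Arndt–Eistert homologation: the acid chloride acylates diazomethane and a second equivalent takes up the HCl; the stereocentres are remote and untouched.

Step 9
Reactants: 14 1-diazo-4-[(2S,5S)-5-[(trimethylsilyl)ethynyl]oxolan-2-yl]butan-2-one
Product: 17 methyl 4-[(2R,5S)-5-ethynyloxolan-2-yl]butanoate, via ketene 15 (not isolated), via silylalkyne methyl ester 16 (not isolated)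
Conditions: hν (365 nm), MeOH, 20 °C; then K2CO3 (cat.), 20 °C
Reagents that add atoms: methanol, CO
Why: photochemical Wolff rearrangement gives the ketene, which methanol traps as the homologated methyl ester, and methoxide then cleaves the C–Si bond in the same pot; a silver salt is avoided because of the alkyne.

Step 10
Reactants: 18 hept-6-yn-1-ol
Product: 19 7-bromohept-1-yne
Conditions: CBr4, PPh3, CH2Cl2, 0 °C
Reagents that add atoms: carbon tetrabromide, BrC(Br)(Br)Br
Why: Appel bromination of the primary alcohol by SN2 displacement of the alkoxyphosphonium.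

Step 11
Reactants: 19 7-bromohept-1-yne
Product: 21 (E)-7-bromo-1-iodohept-1-ene, via alkenylzirconocene chloride 20 (not isolated)
Conditions: Cp2Zr(H)Cl, THF, 20 °C; then I2, 0 °C
Reagents that add atoms: iodine, II
Why: syn-hydrozirconation places zirconium on the terminal carbon and iodinolysis of the C–Zr bond proceeds with retention, so the (E)-iodide should result; the alkyl bromide is inert.

Step 12
Reactants: 21 (E)-7-bromo-1-iodohept-1-ene
Product: 22 [(E)-7-iodohept-6-en-1-yl]triphenylphosphonium bromide
Conditions: PPh3, MeCN, 80 °C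
Reagents that add atoms: triphenylphosphine, c1ccc(cc1)P(c1ccccc1)c1ccccc1
Why: SN2 quaternisation at the primary bromide; the alkenyl iodide does not react with the phosphine in the absence of a metal catalyst.

Step 13
Reactants: 23 prop-2-yn-1-ol (propargyl alcohol)
Product: 24 (E)-3-(tributylstannyl)prop-2-en-1-ol
Conditions: Bu3SnH, AIBN (cat.), neat, 80 °C; chromatography
Reagents that add atoms: tributyltin hydride, CCCC[SnH](CCCC)CCCC
Why: radical hydrostannation adds the stannyl radical to the terminal carbon, and reversible stannyl radical addition equilibrates the product to the (E)-alkenylstannane.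

Step 14
Reactants: 24 (E)-3-(tributylstannyl)prop-2-en-1-ol
Product: 25 (E)-3-(tributylstannyl)prop-2-enal
Conditions: MnO2, CH2Cl2, 20 °C
Reagents that add atoms: none
Why: selective oxidation of the allylic alcohol without touching the C–Sn bond or the alkene geometry.

Step 15
Reactants: 22 [(E)-7-iodohept-6-en-1-yl]triphenylphosphonium bromide; 25 (E)-3-(tributylstannyl)prop-2-enal
Product: 27 tributyl[(1E,3Z,9E)-10-iododeca-1,3,9-trien-1-yl]stannane, via phosphonium ylide 26 (not isolated)
Conditions: NaN(SiMe3)2, THF, −78 °C; then 25, −78 → 0 °C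
Reagents that add atoms: none
Why: Wittig reaction of a non-stabilised ylide under salt-free conditions should give the (Z)-alkene through the kinetically favoured cis-oxaphosphetane; both existing (E)-alkenes are untouched.

Step 16
Reactants: 27 tributyl[(1E,3Z,9E)-10-iododeca-1,3,9-trien-1-yl]stannane
Product: 28 (1E,3Z,9E)-1-bromo-10-iododeca-1,3,9-triene
Conditions: NBS, MeCN, −20 → 0 °C, dark
Reagents that add atoms: N-bromosuccinimide, BrN1C(=O)CCC1=O
Why: bromodestannylation is an ipso substitution at the C–Sn bond that proceeds with retention, so the (E)-bromide should result with the (Z)-alkene intact.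

Step 17
Reactants: 17 methyl 4-[(2R,5S)-5-ethynyloxolan-2-yl]butanoate; 28 (1E,3Z,9E)-1-bromo-10-iododeca-1,3,9-triene
Product: 29 methyl 4-[(2R,5S)-5-[(3E,9Z,11E)-12-bromododeca-3,9,11-trien-1-yn-1-yl]oxolan-2-yl]butanoate (target)
Conditions: Pd(PPh3)4 (5 mol %), CuI (10 mol %), Et3N, THF (degassed), 0 → 20 °C, dark
Reagents that add atoms: none
Why: Sonogashira coupling: oxidative addition of zerovalent palladium to the C–I bond is much faster than to the C–Br bond, and the coupling retains the (E)-geometry, so the enyne should form with the bromodiene intact.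

**Compound list**

1 | furan-2-ylmethanol | OCc1ccco1 | starting material
2 | 6-hydroxy-2H-pyran-3(6H)-one (racemic) | OC1OCC(=O)C=C1 | intermediate
3 | 5-oxo-5,6-dihydro-2H-pyran-2-yl acetate (racemic) | CC(=O)OC1OCC(=O)C=C1 | intermediate
4 | phenyl vinyl sulfide | C=CSc1ccccc1 | starting material
5 | pyrylium-3-olate | [O-]c1ccc[o+]c1 | intermediate
6 | rac-6-(phenylsulfanyl)-8-oxabicyclo[3.2.1]oct-3-en-2-one (exo/endo mixture) | O=C1C=CC2OC1CC2Sc1ccccc1 | intermediate
7 | rac-8-oxabicyclo[3.2.1]octan-2-one | O=C1CCC2CCC1O2 | intermediate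
8 | (1R,5S)-8-oxabicyclo[3.2.1]octan-2-one | O=C1CC[C@@H]2CC[C@H]1O2 | intermediate
9 | (1S,6S)-2,9-dioxabicyclo[4.2.1]nonan-3-one | O=C1CC[C@@H]2CC[C@H](O1)O2 | intermediate
10 | tributyl[(trimethylsilyl)ethynyl]stannane | C[Si](C)(C)C#C[Sn](CCCC)(CCCC)CCCC | starting material
11 | tributylstannyl 3-[(2S,5S)-5-[(trimethylsilyl)ethynyl]oxolan-2-yl]propanoate | CCCC[Sn](CCCC)(CCCC)OC(=O)CC[C@@H]1CC[C@@H](C#C[Si](C)(C)C)O1 | intermediate
12 | 3-[(2S,5S)-5-[(trimethylsilyl)ethynyl]oxolan-2-yl]propanoic acid | OC(=O)CC[C@@H]1CC[C@@H](C#C[Si](C)(C)C)O1 | intermediate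
13 | 3-[(2S,5S)-5-[(trimethylsilyl)ethynyl]oxolan-2-yl]propanoyl chloride | ClC(=O)CC[C@@H]1CC[C@@H](C#C[Si](C)(C)C)O1 | intermediate
14 | 1-diazo-4-[(2S,5S)-5-[(trimethylsilyl)ethynyl]oxolan-2-yl]butan-2-one | [N-]=[N+]=CC(=O)CC[C@@H]1CC[C@@H](C#C[Si](C)(C)C)O1 | intermediate
15 | 4-[(2R,5S)-5-[(trimethylsilyl)ethynyl]oxolan-2-yl]but-1-en-1-one (ketene) | O=C=CCC[C@@H]1CC[C@@H](C#C[Si](C)(C)C)O1 | intermediate
16 | methyl 4-[(2R,5S)-5-[(trimethylsilyl)ethynyl]oxolan-2-yl]butanoate | COC(=O)CCC[C@@H]1CC[C@@H](C#C[Si](C)(C)C)O1 | intermediate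
17 | methyl 4-[(2R,5S)-5-ethynyloxolan-2-yl]butanoate | COC(=O)CCC[C@@H]1CC[C@@H](C#C)O1 | intermediate
18 | hept-6-yn-1-ol | OCCCCCC#C | starting material
19 | 7-bromohept-1-yne | BrCCCCCC#C | intermediate
20 | [(E)-7-bromohept-1-en-1-yl]chlorobis(cyclopentadienyl)zirconium | Cl[Zr](C1C=CC=C1)(C1C=CC=C1)/C=C/CCCCCBr | intermediate
21 | (E)-7-bromo-1-iodohept-1-ene | I/C=C/CCCCCBr | intermediate
22 | [(E)-7-iodohept-6-en-1-yl]triphenylphosphonium bromide | I/C=C/CCCCC[P+](c1ccccc1)(c1ccccc1)c1ccccc1.[Br-] | intermediate
23 | prop-2-yn-1-ol | OCC#C | starting material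
24 | (E)-3-(tributylstannyl)prop-2-en-1-ol | OC/C=C/[Sn](CCCC)(CCCC)CCCC | intermediate
25 | (E)-3-(tributylstannyl)prop-2-enal | O=C/C=C/[Sn](CCCC)(CCCC)CCCC | intermediate
26 | [(E)-7-iodohept-6-en-1-ylidene]triphenylphosphorane | I/C=C/CCCCC=P(c1ccccc1)(c1ccccc1)c1ccccc1 | intermediate
27 | tributyl[(1E,3Z,9E)-10-iododeca-1,3,9-trien-1-yl]stannane | CCCC[Sn](CCCC)(CCCC)/C=C/C=C\CCCC/C=C/I | intermediate
28 | (1E,3Z,9E)-1-bromo-10-iododeca-1,3,9-triene | Br/C=C/C=C\CCCC/C=C/I | intermediate
29 | methyl 4-[(2R,5S)-5-[(3E,9Z,11E)-12-bromododeca-3,9,11-trien-1-yn-1-yl]oxolan-2-yl]butanoate | COC(=O)CCC[C@@H]1CC[C@@H](C#C/C=C/CCCC/C=C\C=C\Br)O1 | target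

**Step count and risks**

Total steps: 17. Longest linear sequence: 10 steps (steps 1–9 and 17).

Steps most likely to fail:

1. Step 3. Dimerisation of the ylide may outrun the cycloaddition with the only moderately reactive vinyl sulfide, leaving low conversion to the bicycle. Fallback, from 3 back to 7: the ylide is generated in the same way but trapped by acrolein, an electron-poor partner of established reactivity towards this ylide, to give rac-2-oxo-8-oxabicyclo[3.2.1]oct-3-ene-6-carbaldehyde F1. The formyl helper is then removed by decarbonylation with RhCl(PPh3)3 (1 equiv, toluene, 110 °C) to give rac-8-oxabicyclo[3.2.1]oct-3-en-2-one F2. Hydrogenation of F2 (H2, Pd/C, EtOAc) returns to 7.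

2. Step 7. Facial discrimination in the attack on the oxolanylium ion may be insufficient, giving the cis isomer alongside the trans, and protodestannylation may erode the reagent. Fallback, from 9 back to 12, in a radical instead of a cationic manifold: 9 is opened with PhSeH and catalytic BF3·OEt2 (CH2Cl2, −40 °C) to 3-[(2R)-5-(phenylselanyl)oxolan-2-yl]propanoic acid F3 (both C5 epimers). The oxolan-2-yl radical released from F3 with (Bu3Sn)2 under irradiation (benzene) is trapped by phenyl (trimethylsilyl)ethynyl sulfone through addition and β-elimination of the sulfonyl radical. Attack anti to the side chain should give 12.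

3. Step 5. The enzyme may discriminate the two enantiomers too weakly, or over-conversion may erode the recovery of the wanted ketone. Fallback, from 7 back to 8, by a covalent resolution: 7 is ketalised with (1R,2R)-1,2-diphenylethane-1,2-diol (TsOH, toluene, azeotropic removal of water). This gives the diastereomers (1R,4'R,5S,5'R)-4',5'-diphenylspiro[8-oxabicyclo[3.2.1]octane-2,2'-[1,3]dioxolane] F4 and (1S,4'R,5R,5'R)-4',5'-diphenylspiro[8-oxabicyclo[3.2.1]octane-2,2'-[1,3]dioxolane] F5, which are separated by chromatography or crystallisation. Hydrolysis of F4 (aq. HCl, THF) gives 8.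

Further compounds
F1 | step 3 | rac-2-oxo-8-oxabicyclo[3.2.1]oct-3-ene-6-carbaldehyde (exo/endo mixture) | O=C1C=CC2OC1CC2C=O
F2 | step 3 | rac-8-oxabicyclo[3.2.1]oct-3-en-2-one | O=C1C=CC2CCC1O2
F3 | step 7 | 3-[(2R)-5-(phenylselanyl)oxolan-2-yl]propanoic acid (both C5 epimers) | OC(=O)CC[C@@H]1CCC([Se]c2ccccc2)O1
F4 | step 5 | (1R,4'R,5S,5'R)-4',5'-diphenylspiro[8-oxabicyclo[3.2.1]octane-2,2'-[1,3]dioxolane] | c1ccccc1[C@H]1OC2(CC[C@@H]3CC[C@H]2O3)O[C@@H]1c1ccccc1
F5 | step 5 | (1S,4'R,5R,5'R)-4',5'-diphenylspiro[8-oxabicyclo[3.2.1]octane-2,2'-[1,3]dioxolane] | c1ccccc1[C@H]1OC2(CC[C@H]3CC[C@@H]2O3)O[C@@H]1c1ccccc1
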